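The plan cuts arene bond C6–C1 (C1 side chain, C2 H, C3 OH, C4 CH3, C5 OH, C6 OAc) and unfolds the benzene ring to a squarate-derived cyclobutenone. The key step exploits the oxygen pattern. O3 and O6 are para and O5 flanks O6, so C3–C6 are the four squarate carbons. C2 and C1 are an E-alkene that already carries the (S)-side chain. Heating the precursor, a 4-dienyl-4-silyloxy-2-tert-butoxy-3-methylcyclobutenone, should give the pentasubstituted benzene in one operation by 4π opening, 6π closure and enolisation, with O6 alone free for acetylation. The stereocentre comes from methyl (S)-glycidate. O5 is switched from tert-butyl to silyl before the angelate is installed.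

Key step: step 11

Remark: the quaternary ring carbon of the cyclobutenones made in steps 9 and 10 forms as both epimers and is drawn without configuration, because step 11 makes it planar.

Step 1
Reactants: 1 methyl (S)-oxirane-2-carboxylate (methyl (S)-glycidate); 2 2-methylprop-1-enylmagnesium bromide
Product: 3 methyl (2S)-2-hydroxy-5-methylhex-4-enoate
Conditions: CuI (10 mol %), THF, −40 °C
Reagents that add atoms: none
Why: Copper-catalysed SN2 opening of a terminal epoxide by an alkenyl Grignard reagent takes place at the unhindered CH2 faster than addition to the ester at this temperature, so the C2–O bond and the purchased (S) configuration stay untouched.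

Step 2
Reactants: 3 methyl (2S)-2-hydroxy-5-methylhex-4-enoate
Product: 4 methyl (2S)-5-methyl-2-(triethylsilyloxy)hex-4-enoate
Conditions: Et3SiCl, imidazole, CH2Cl2, 0 °C → rt
Reagents that add atoms: chlorotriethylsilane, CC[Si](Cl)(CC)CC
Why: Imidazole-promoted O-silylation gives a triethylsilyl ether that withstands organolithium reagents and can later be removed in the presence of aryl tert-butyldimethylsilyl ethers.

Step 3
Reactants: 4 methyl (2S)-5-methyl-2-(triethylsilyloxy)hex-4-enoate
Product: 5 (2S)-N-methoxy-N,5-dimethyl-2-(triethylsilyloxy)hex-4-enamide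
Conditions: MeNH(OMe)·HCl, i-PrMgCl, THF, −20 → 0 °C
Reagents that add atoms: N,O-dimethylhydroxylamine hydrochloride, CNOC.Cl
Why: Weinreb amide formation by aminolysis of the ester with the chloromagnesium amide is fast below 0 °C, where the alpha-silyloxy stereocentre should not be enolised.

Step 4
Reactants: 5 (2S)-N-methoxy-N,5-dimethyl-2-(triethylsilyloxy)hex-4-enamide; 6 trimethylsilylacetylene
Product: 8 (4S)-7-methyl-4-(triethylsilyloxy)-1-(trimethylsilyl)oct-6-en-1-yn-3-one, via lithium trimethylsilylacetylide 7 (not isolated)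
Conditions: 6, n-BuLi, THF, −78 °C; then 5, −78 → −20 °C
Reagents that add atoms: none
Why: In the Weinreb ketone synthesis the chelated tetrahedral adduct survives until work-up, so the acetylide adds only once and the ynone never meets a basic nucleophile.

Step 5
Reactants: 8 (4S)-7-methyl-4-(triethylsilyloxy)-1-(trimethylsilyl)oct-6-en-1-yn-3-one
Product: 10 (4S)-7-methyl-3-methylidene-4-(triethylsilyloxy)oct-6-en-1-yne, via C-silylated enyne 9 (not isolated)
Conditions: Ph3PCH3Br, KN(SiMe3)2, THF, 0 °C; then 8, −78 → 0 °C; then MeOH, K2CO3 (cat.), rt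
Reagents that add atoms: methyltriphenylphosphonium bromide, C[P+](c1ccccc1)(c1ccccc1)c1ccccc1.[Br-]
Why: In this Wittig methylenation the very electrophilic ynone carbonyl should be attacked 1,2 at −78 °C faster than it is enolised, the silyl cap hinders conjugate addition, and base-catalysed methanolysis of the alkynyl C–Si bond in the same flask frees the terminal alkyne without harming the triethylsilyl ether.

Step 6
Reactants: 10 (4S)-7-methyl-3-methylidene-4-(triethylsilyloxy)oct-6-en-1-yne
Product: 12 (1E,4S)-1-iodo-7-methyl-3-methylidene-4-(triethylsilyloxy)octa-1,6-diene, via alkenyl-ZrCp2Cl species 11 (not isolated)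
Conditions: Cp2Zr(H)Cl, THF, rt, dark; then I2, −78 → 0 °C
Reagents that add atoms: iodine, II
Why: Hydrozirconation adds H and Zr syn to the terminal alkyne (Zr on the terminal carbon) in preference to the 1,1-disubstituted and trisubstituted alkenes, and iodinolysis of the C–Zr bond with retention fixes the E geometry.

Step 7
Reactants: 13 squaric acid
Product: 14 disilver squarate (Ag2C4O4)
Conditions: AgNO3 (2 equiv), H2O, rt, dark; filter, dry
Reagents that add atoms: silver nitrate, [Ag+].[O-][N+](=O)[O-]
Why: Salt metathesis precipitates the very insoluble silver salt, which provides a squarate that can be alkylated on oxygen.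

Step 8
Reactants: 14 disilver squarate (Ag2C4O4)
Product: 15 di-tert-butyl squarate (3,4-di-tert-butoxycyclobut-3-ene-1,2-dione)
Conditions: t-BuCl, Et2O, rt, dark
Reagents that add atoms: tert-butyl chloride, CC(C)(C)Cl
Why: SN1-type O-alkylation of the silver salt, driven by precipitation of AgCl, is the established access to this ester, which acid-catalysed esterification with tert-butanol cannot give.

Step 9
Reactants: 12 (1E,4S)-1-iodo-7-methyl-3-methylidene-4-(triethylsilyloxy)octa-1,6-diene; 15 di-tert-butyl squarate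
Product: 18 2,3-di-tert-butoxy-4-(tert-butyldimethylsilyloxy)-4-[(1E,4S)-7-methyl-3-methylidene-4-(triethylsilyloxy)octa-1,6-dienyl]cyclobut-2-en-1-one, via dienyllithium 16 (not isolated), via lithium alkoxide adduct 17 (not isolated)
Conditions: 12, t-BuLi (2 equiv), Et2O, −78 °C; then 15, THF, −78 °C; then TBSOTf (1.05 equiv), −78 → −20 °C; cold aq NaHCO3
Reagents that add atoms: tert-butyldimethylsilyl trifluoromethanesulfonate, CC(C)(C)[Si](C)(C)OS(=O)(=O)C(F)(F)F
Why: Iodine–lithium exchange keeps the E geometry, the alkenyllithium adds 1,2 to one of the two equivalent squarate carbonyls, and the tertiary alkoxide is silylated in the cold before it can fragment, with the new quaternary carbon formed unselectively and erased in step 11.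

Step 10
Reactants: 18 2,3-di-tert-butoxy-4-(tert-butyldimethylsilyloxy)-4-[(1E,4S)-7-methyl-3-methylidene-4-(triethylsilyloxy)octa-1,6-dienyl]cyclobut-2-en-1-one
Product: 21 2-tert-butoxy-4-(tert-butyldimethylsilyloxy)-3-methyl-4-[(1E,4S)-7-methyl-3-methylidene-4-(triethylsilyloxy)octa-1,6-dienyl]cyclobut-2-en-1-one, via methyl adduct alkoxide 19 (not isolated), via tertiary trifluoroacetate 20 (not isolated)
Conditions: MeLi, THF, −78 °C; then (CF3CO)2O, −78 → 0 °C; cold aq NaHCO3
Reagents that add atoms: methyllithium, [Li]C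
Why: In this squarate 1,3-carbonyl transposition, 1,2-addition of MeLi followed by trifluoroacetylation and ionisation gives a tert-butoxy-stabilised cyclobutenyl cation that sheds its tert-butyl group as isobutene to form the new ketone, and since C1 and C3 are both bonded to C4, the methyl group must end next to the silyloxy-bearing carbon even if some MeLi adds in the conjugate sense.

Step 11
Reactants: 21 2-tert-butoxy-4-(tert-butyldimethylsilyloxy)-3-methyl-4-[(1E,4S)-7-methyl-3-methylidene-4-(triethylsilyloxy)octa-1,6-dienyl]cyclobut-2-en-1-one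
Product: 24 6-tert-butoxy-4-(tert-butyldimethylsilyloxy)-5-methyl-2-[(3S)-6-methyl-3-(triethylsilyloxy)hepta-1,5-dien-2-yl]phenol, via dienylketene 22 (not isolated), via cyclohexadienone 23 (not isolated)
Conditions: degassed toluene (0.02 M), 110 °C, Ar
Reagents that add atoms: none
Why: Thermal conrotatory 4π opening of the C1–C4 bond of 21 gives ketene 22, in which the silyloxy donor has turned outward and the dienyl group inward, so the ketene carbon lies beside the far end of the first alkene. Disrotatory 6π electrocyclisation then joins these two carbons (arene bond C6–C1, closing the six-membered carbocycle) to give dienone 23, and enolisation delivers the benzene ring of 24. This is the known thermal ring expansion of squarate-derived 4-alkenyl-4-oxycyclobutenones (Moore rearrangement). No stereocentre is created: ring C4 becomes planar, so both epimers of 21 converge, and the (S)-carbinol is a spectator. The step needs torquoselectivity, which the oxygen donor on C4 secures, and 6π rather than 8π closure, which the E geometry of the first alkene secures because the terminal methylidene cannot reach the ketene. The differentiation of the oxygens follows from the mechanism, since only the ketene oxygen ends as OH (O6) while O3 stays silylated and O5 stays tert-butylated.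

Step 12
Reactants: 24 6-tert-butoxy-4-(tert-butyldimethylsilyloxy)-5-methyl-2-[(3S)-6-methyl-3-(triethylsilyloxy)hepta-1,5-dien-2-yl]phenol
Product: 25 2-tert-butoxy-4-(tert-butyldimethylsilyloxy)-3-methyl-6-[(3S)-6-methyl-3-(triethylsilyloxy)hepta-1,5-dien-2-yl]phenyl acetate
Conditions: Ac2O, Et3N, DMAP (cat.), CH2Cl2, 0 °C → rt
Reagents that add atoms: acetic anhydride, CC(=O)OC(C)=O
Why: DMAP-catalysed acetylation reaches even a doubly flanked phenol, and O6 is the only free hydroxyl in the molecule.

Step 13
Reactants: 25 2-tert-butoxy-4-(tert-butyldimethylsilyloxy)-3-methyl-6-[(3S)-6-methyl-3-(triethylsilyloxy)hepta-1,5-dien-2-yl]phenyl acetate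
Product: 26 2,4-bis(tert-butyldimethylsilyloxy)-3-methyl-6-[(3S)-6-methyl-3-(triethylsilyloxy)hepta-1,5-dien-2-yl]phenyl acetate
Conditions: TBSOTf (2 equiv), 2,6-lutidine (3 equiv), CH2Cl2, 0 °C → rt
Reagents that add atoms: tert-butyldimethylsilyl trifluoromethanesulfonate, CC(C)(C)[Si](C)(C)OS(=O)(=O)C(F)(F)F
Why: In this silyl triflate-mediated dealkylation of a tert-butyl ether, O-silylation of the crowded, out-of-plane O5 ether triggers loss of isobutene while 2,6-lutidine takes up the acid, so neither alkene meets a protic acid and O5 ends with the same fluoride-labile group as O3 before the allylic ester exists.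

Step 14
Reactants: 26 2,4-bis(tert-butyldimethylsilyloxy)-3-methyl-6-[(3S)-6-methyl-3-(triethylsilyloxy)hepta-1,5-dien-2-yl]phenyl acetate
Product: 27 2,4-bis(tert-butyldimethylsilyloxy)-6-[(3S)-3-hydroxy-6-methylhepta-1,5-dien-2-yl]-3-methylphenyl acetate
Conditions: AcOH–THF–H2O (3:1:1), rt
Reagents that add atoms: none
Why: Acid-catalysed silyl ether solvolysis cleaves the secondary alkyl triethylsilyl ether far faster than the bulkier, acid-resistant aryl tert-butyldimethylsilyl ethers, and the aryl acetate is inert at this acidity.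

Step 15
Reactants: 27 2,4-bis(tert-butyldimethylsilyloxy)-6-[(3S)-3-hydroxy-6-methylhepta-1,5-dien-2-yl]-3-methylphenyl acetate; 28 angelic acid ((Z)-2-methylbut-2-enoic acid)
Product: 30 (3S)-2-[2-acetoxy-3,5-bis(tert-butyldimethylsilyloxy)-4-methylphenyl]-6-methylhepta-1,5-dien-3-yl (Z)-2-methylbut-2-enoate, via mixed anhydride 29 (not isolated)
Conditions: 28, 2,4,6-trichlorobenzoyl chloride, Et3N (1 equiv each), toluene, rt; then 27, 80 °C (no DMAP, no excess amine)
Reagents that add atoms: none
Why: In this Yamaguchi-type mixed-anhydride esterification the alcohol attacks the less hindered angeloyl carbonyl of 29, the absence of a nucleophilic catalyst protects the Z geometry, the absence of free base keeps transfer of the O6 acetyl to the carbinol slow, and the C–O bond of the stereocentre is not touched.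

Step 16
Reactants: 30 (3S)-2-[2-acetoxy-3,5-bis(tert-butyldimethylsilyloxy)-4-methylphenyl]-6-methylhepta-1,5-dien-3-yl (Z)-2-methylbut-2-enoate
Product: 31 (3S)-2-(2-acetoxy-3,5-dihydroxy-4-methylphenyl)-6-methylhepta-1,5-dien-3-yl (Z)-2-methylbut-2-enoate (CNP0147405.1)
Conditions: HF·pyridine, pyridine, THF, 0 °C → rt; pH 7 buffer work-up
Reagents that add atoms: none
Why: Fluoride-driven cleavage of both aryl silyl ethers in a mildly acidic medium builds up no phenoxide, so the O6 acetate should not move to O5, and both esters and all three alkenes are left alone.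

Compound list
1 | methyl (S)-oxirane-2-carboxylate (methyl (S)-glycidate) | COC(=O)[C@@H]1CO1 | starting material
2 | 2-methylprop-1-enylmagnesium bromide | CC(C)=C[Mg]Br | starting material
3 | methyl (2S)-2-hydroxy-5-methylhex-4-enoate | COC(=O)[C@@H](O)CC=C(C)C | intermediate
4 | methyl (2S)-5-methyl-2-(triethylsilyloxy)hex-4-enoate | COC(=O)[C@@H](O[Si](CC)(CC)CC)CC=C(C)C | intermediate
5 | (2S)-N-methoxy-N,5-dimethyl-2-(triethylsilyloxy)hex-4-enamide | CON(C)C(=O)[C@@H](O[Si](CC)(CC)CC)CC=C(C)C | intermediate
6 | trimethylsilylacetylene | C#C[Si](C)(C)C | starting material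
7 | lithium trimethylsilylacetylide | [Li]C#C[Si](C)(C)C | intermediate
8 | (4S)-7-methyl-4-(triethylsilyloxy)-1-(trimethylsilyl)oct-6-en-1-yn-3-one | C[Si](C)(C)C#CC(=O)[C@@H](O[Si](CC)(CC)CC)CC=C(C)C | intermediate
9 | (4S)-7-methyl-3-methylidene-4-(triethylsilyloxy)-1-(trimethylsilyl)oct-6-en-1-yne | C[Si](C)(C)C#CC(=C)[C@@H](O[Si](CC)(CC)CC)CC=C(C)C | intermediate
10 | (4S)-7-methyl-3-methylidene-4-(triethylsilyloxy)oct-6-en-1-yne | C#CC(=C)[C@@H](O[Si](CC)(CC)CC)CC=C(C)C | intermediate
11 | chlorobis(cyclopentadienyl)[(1E,4S)-7-methyl-3-methylidene-4-(triethylsilyloxy)octa-1,6-dienyl]zirconium (cyclopentadienyl rings written sigma-bonded) | Cl[Zr](/C=C/C(=C)[C@@H](O[Si](CC)(CC)CC)CC=C(C)C)(C1C=CC=C1)C1C=CC=C1 | intermediate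
12 | (1E,4S)-1-iodo-7-methyl-3-methylidene-4-(triethylsilyloxy)octa-1,6-diene | I/C=C/C(=C)[C@@H](O[Si](CC)(CC)CC)CC=C(C)C | intermediate
13 | squaric acid | O=C1C(O)=C(O)C1=O | starting material
14 | disilver squarate (Ag2C4O4) | [Ag+].[Ag+].[O-]C1=C([O-])C(=O)C1=O | intermediate
15 | di-tert-butyl squarate | CC(C)(C)OC1=C(OC(C)(C)C)C(=O)C1=O | intermediate
16 | [(1E,4S)-7-methyl-3-methylidene-4-(triethylsilyloxy)octa-1,6-dienyl]lithium | [Li]/C=C/C(=C)[C@@H](O[Si](CC)(CC)CC)CC=C(C)C | intermediate
17 | lithium alkoxide of 2,3-di-tert-butoxy-4-hydroxy-4-dienylcyclobut-2-en-1-one (both epimers at ring C4) | [Li]OC1(/C=C/C(=C)[C@@H](O[Si](CC)(CC)CC)CC=C(C)C)C(=O)C(OC(C)(C)C)=C1OC(C)(C)C | intermediate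
18 | 2,3-di-tert-butoxy-4-(tert-butyldimethylsilyloxy)-4-[(1E,4S)-7-methyl-3-methylidene-4-(triethylsilyloxy)octa-1,6-dienyl]cyclobut-2-en-1-one (both epimers at ring C4) | O=C1C(OC(C)(C)C)=C(OC(C)(C)C)C1(O[Si](C)(C)C(C)(C)C)/C=C/C(=C)[C@@H](O[Si](CC)(CC)CC)CC=C(C)C | intermediate
19 | lithium alkoxide from 1,2-addition of MeLi to 18 | [Li]OC1(C)C(OC(C)(C)C)=C(OC(C)(C)C)C1(O[Si](C)(C)C(C)(C)C)/C=C/C(=C)[C@@H](O[Si](CC)(CC)CC)CC=C(C)C | intermediate
20 | trifluoroacetate of the tertiary cyclobutenol derived from 19 | O=C(OC1(C)C(OC(C)(C)C)=C(OC(C)(C)C)C1(O[Si](C)(C)C(C)(C)C)/C=C/C(=C)[C@@H](O[Si](CC)(CC)CC)CC=C(C)C)C(F)(F)F | intermediate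
21 | 2-tert-butoxy-4-(tert-butyldimethylsilyloxy)-3-methyl-4-[(1E,4S)-7-methyl-3-methylidene-4-(triethylsilyloxy)octa-1,6-dienyl]cyclobut-2-en-1-one (both epimers at ring C4; precursor of the key step) | O=C1C(OC(C)(C)C)=C(C)C1(O[Si](C)(C)C(C)(C)C)/C=C/C(=C)[C@@H](O[Si](CC)(CC)CC)CC=C(C)C | intermediate
22 | dienylketene from ring opening of 21 (dienyl group cis to the ketene, silyloxy group trans) | O=C=C(OC(C)(C)C)/C(C)=C(/O[Si](C)(C)C(C)(C)C)\C=C\C(=C)[C@@H](O[Si](CC)(CC)CC)CC=C(C)C | intermediate
23 | 2-tert-butoxy-4-(tert-butyldimethylsilyloxy)-3-methyl-6-[(3S)-6-methyl-3-(triethylsilyloxy)hepta-1,5-dien-2-yl]cyclohexa-2,4-dien-1-one | O=C1C(OC(C)(C)C)=C(C)C(O[Si](C)(C)C(C)(C)C)=CC1C(=C)[C@@H](O[Si](CC)(CC)CC)CC=C(C)C | intermediate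
24 | 6-tert-butoxy-4-(tert-butyldimethylsilyloxy)-5-methyl-2-[(3S)-6-methyl-3-(triethylsilyloxy)hepta-1,5-dien-2-yl]phenol (product of the key step) | C=C(c1cc(O[Si](C)(C)C(C)(C)C)c(C)c(OC(C)(C)C)c1O)[C@H](CC=C(C)C)O[Si](CC)(CC)CC | intermediate
25 | 2-tert-butoxy-4-(tert-butyldimethylsilyloxy)-3-methyl-6-[(3S)-6-methyl-3-(triethylsilyloxy)hepta-1,5-dien-2-yl]phenyl acetate | C=C(c1cc(O[Si](C)(C)C(C)(C)C)c(C)c(OC(C)(C)C)c1OC(C)=O)[C@H](CC=C(C)C)O[Si](CC)(CC)CC | intermediate
26 | 2,4-bis(tert-butyldimethylsilyloxy)-3-methyl-6-[(3S)-6-methyl-3-(triethylsilyloxy)hepta-1,5-dien-2-yl]phenyl acetate | C=C(c1cc(O[Si](C)(C)C(C)(C)C)c(C)c(O[Si](C)(C)C(C)(C)C)c1OC(C)=O)[C@H](CC=C(C)C)O[Si](CC)(CC)CC | intermediate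
27 | 2,4-bis(tert-butyldimethylsilyloxy)-6-[(3S)-3-hydroxy-6-methylhepta-1,5-dien-2-yl]-3-methylphenyl acetate | C=C(c1cc(O[Si](C)(C)C(C)(C)C)c(C)c(O[Si](C)(C)C(C)(C)C)c1OC(C)=O)[C@H](CC=C(C)C)O | intermediate
28 | angelic acid ((Z)-2-methylbut-2-enoic acid) | C/C=C(/C)C(=O)O | starting material
29 | (Z)-2-methylbut-2-enoic 2,4,6-trichlorobenzoic anhydride | C/C=C(/C)C(=O)OC(=O)c1c(Cl)cc(Cl)cc1Cl | intermediate
30 | (3S)-2-[2-acetoxy-3,5-bis(tert-butyldimethylsilyloxy)-4-methylphenyl]-6-methylhepta-1,5-dien-3-yl (Z)-2-methylbut-2-enoate | C=C(c1cc(O[Si](C)(C)C(C)(C)C)c(C)c(O[Si](C)(C)C(C)(C)C)c1OC(C)=O)[C@H](CC=C(C)C)OC(=O)/C(C)=C\C | intermediate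
31 | (3S)-2-(2-acetoxy-3,5-dihydroxy-4-methylphenyl)-6-methylhepta-1,5-dien-3-yl (Z)-2-methylbut-2-enoate (CNP0147405.1) | C=C(c1cc(O)c(C)c(O)c1OC(C)=O)[C@H](CC=C(C)C)OC(=O)/C(C)=C\C | target

Total step count: 16. Longest linear sequence: 14 steps (steps 1–6 and 9–16). Steps 7 and 8 form the short squarate branch.

Steps most likely to fail

**Step 11 (key step).**
- What may go wrong: the bulky silyl ether may slow the ring opening. At the temperature then needed, loss of isobutene from the tert-butoxy group or thermal oligomerisation of the 2-substituted diene could overtake the 6π closure.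
- Fallback, from 21 back to 24: the O3/O6 differentiation is no longer built into the cyclobutenone but is made afterwards by sterics.
- Et3N·3HF in MeCN should remove both silyl groups and give the cyclobutenone diol F1.
- Et3SiCl (1 equiv) and imidazole in CH2Cl2 at −20 °C should re-silylate only the secondary carbinol and give the 4-hydroxycyclobutenone F2. This is the sterically least demanding and best-studied substrate type of this ring expansion.
- Heating F2 in degassed toluene should give the hydroquinone F3, which is kept under argon.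
- TBSCl (1 equiv) and imidazole in DMF at 0 °C should silylate O3, whose neighbours are only H and CH3. O6 is buried between the tert-butoxy group and the side chain, so this should return to 24.

**Step 13.**
- What may go wrong: O-silylation of the doubly ortho-flanked ether may be slow, silyl groups may exchange at the side-chain oxygen, or the tert-butyl cation may be captured by ring carbon C2.
- Fallback, from 25 to 31: the tert-butyl group is kept to the end and removed by protic acidolysis.
- Aqueous acetic acid as in step 14 should convert 25 into the tert-butyl-protected carbinol F4.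
- Mixed anhydride 29 as in step 15 should give the tert-butyl-protected angelate F5.
- A short exposure to CF3CO2H in CH2Cl2 at −10 °C should free O5 and give the monosilylated phenol F6.
- HF·pyridine as in step 16 should then give 31.
- The acid step should be tolerable there because O3 and O5 are meta to C1, so they do not activate the styrene-type alkene towards protonation. The prenyl alkene remains the group to watch.

**Step 15.**
- What may go wrong: the Z geometry may erode once the acid is activated, acylation of the hindered carbinol may be slow, and during long heating the acetyl group may transfer from O6 to the carbinol oxygen.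
- Fallback, from 27 to 30: the Z-alkene is built on the ester instead of being carried through an acyl transfer.
- Carbodiimide coupling of 27 with 2-[bis(2,2,2-trifluoroethoxy)phosphoryl]propanoic acid (EDC·HCl, DMAP cat., CH2Cl2, 0 °C) is fast even with hindered alcohols and should give the phosphonopropionate F7.
- Still–Gennari olefination (KN(SiMe3)2, 18-crown-6, THF, −78 °C, then acetaldehyde) should then give 30, with the Z geometry set under kinetic control.

Further compounds
F1 | step 11 | 2-tert-butoxy-4-hydroxy-4-[(1E,4S)-4-hydroxy-7-methyl-3-methylideneocta-1,6-dienyl]-3-methylcyclobut-2-en-1-one | O=C1C(OC(C)(C)C)=C(C)C1(O)/C=C/C(=C)[C@@H](O)CC=C(C)C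
F2 | step 11 | 2-tert-butoxy-4-hydroxy-3-methyl-4-[(1E,4S)-7-methyl-3-methylidene-4-(triethylsilyloxy)octa-1,6-dienyl]cyclobut-2-en-1-one | O=C1C(OC(C)(C)C)=C(C)C1(O)/C=C/C(=C)[C@@H](O[Si](CC)(CC)CC)CC=C(C)C
F3 | step 11 | 2-tert-butoxy-3-methyl-6-[(3S)-6-methyl-3-(triethylsilyloxy)hepta-1,5-dien-2-yl]benzene-1,4-diol | C=C(c1cc(O)c(C)c(OC(C)(C)C)c1O)[C@H](CC=C(C)C)O[Si](CC)(CC)CC
F4 | step 13 | 2-tert-butoxy-4-(tert-butyldimethylsilyloxy)-6-[(3S)-3-hydroxy-6-methylhepta-1,5-dien-2-yl]-3-methylphenyl acetate | C=C(c1cc(O[Si](C)(C)C(C)(C)C)c(C)c(OC(C)(C)C)c1OC(C)=O)[C@H](CC=C(C)C)O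
F5 | step 13 | (3S)-2-[2-acetoxy-3-tert-butoxy-5-(tert-butyldimethylsilyloxy)-4-methylphenyl]-6-methylhepta-1,5-dien-3-yl (Z)-2-methylbut-2-enoate | C=C(c1cc(O[Si](C)(C)C(C)(C)C)c(C)c(OC(C)(C)C)c1OC(C)=O)[C@H](CC=C(C)C)OC(=O)/C(C)=C\C
F6 | step 13 | (3S)-2-[2-acetoxy-5-(tert-butyldimethylsilyloxy)-3-hydroxy-4-methylphenyl]-6-methylhepta-1,5-dien-3-yl (Z)-2-methylbut-2-enoate | C=C(c1cc(O[Si](C)(C)C(C)(C)C)c(C)c(O)c1OC(C)=O)[C@H](CC=C(C)C)OC(=O)/C(C)=C\C
F7 | step 15 | (3S)-2-[2-acetoxy-3,5-bis(tert-butyldimethylsilyloxy)-4-methylphenyl]-6-methylhepta-1,5-dien-3-yl 2-[bis(2,2,2-trifluoroethoxy)phosphoryl]propanoate (both epimers at the phosphonate carbon) | C=C(c1cc(O[Si](C)(C)C(C)(C)C)c(C)c(O[Si](C)(C)C(C)(C)C)c1OC(C)=O)[C@H](CC=C(C)C)OC(=O)C(C)P(=O)(OCC(F)(F)F)OCC(F)(F)F
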